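The readings are calculated from invented constants; scatter was added.

The ratio to watch is the chain ceiling, 452 for winter: G charged over the Z that stays once each Q has taken one Z, both per starting volume. That Q poisons Z is my guess from the lag in the earlier runs. The average length is then the ceiling times the share of G in X, divided by the share of that Z budget that has begun chains.

the same everywhere: Z 29 µM; Q 6.9 µM
- south-east: G 12 mM (fed, over 8.0 h); run made earlier; the fed solution adds 1.0 times the starting volume
- west: G 16 mM (fed, over 8.0 h); run made earlier; the fed solution adds 1.0 times the starting volume
- north-west: G 35 mM (fed, over 8.0 h); run made earlier; the fed solution adds 1.0 times the starting volume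
- winter: G 10 mM (fed, over 8.0 h); the fed solution adds 1.0 times the starting volume; time 8.0 h
- midnight: G 30 mM (fed, over 8.0 h); the fed solution adds 1.0 times the starting volume; time 8.0 h

| run | time / h | X / % | G / % |
|---|---|---|---|
| south-east | 0.833 | 0.4 | 9.5 |
| south-east | 1.50 | 1.6 | 16.7 |
| south-east | 2.50 | 8.0 | 20.9 |
| south-east | 3.00 | 13.1 | 21.5 |
| south-east | 4.00 | 24.2 | 21.2 |
| west | 0.333 | 0.1 | 4.1 |
| west | 1.00 | 0.3 | 11.6 |
| west | 2.00 | 5.1 | 18.0 |
| west | 3.00 | 15.6 | 19.6 |
| west | 4.00 | 26.6 | 19.1 |
| north-west | 0.833 | 0.8 | 10.0 |
| north-west | 1.50 | 3.9 | 13.8 |
| north-west | 2.50 | 14.0 | 15.3 |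
| north-west | 3.00 | 19.8 | 15.4 |
| north-west | 4.00 | 31.1 | 15.4 |

(each reading ± 0.3 percentage points)

- charges are per starting volume, the dose included; the dosed solution carries all of it
- the average divides the monomer in chains by the number of chains begun, living and dead together
- the analysis behind the earlier runs scatters by 0.3 percentage points, standard deviation
- the earlier runs do not show the number of chains; that part of a forecast is a guess
- percentages count the whole charge, also what has not yet gone in

* which of the two ends with the longer chains by the average number of monomer units in a chain (chains begun, living or dead) ("neither" if they lie within 10 %) (winter / midnight / neither)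
* average number of monomer units in a chain (chains begun, living or dead) at the end, winter
* average number of monomer units in a chain (chains begun, living or dead) at the end, midnight

Turn the G charge first. By hand, midnight's ceiling is 1360, or 3.00 times winter's. In the readings, going from 12 mM to 35 mM of G moved X at 4.00 h from 24.2 % to 31.1 %, so the share in X holds up on a richer feed.

Turn Z next. By hand, cutting [Z] lifts the ceiling steeply, but once [G] levels off its uptake looks pseudo-first-order, with the growing ends in the constant, so I expect the X share to pay. The earlier runs hold Z and Q fixed, so this stays an expectation.

Turn the time last. Dosing ends at 8.0 h, and I carry the last hourly gain of X forward, using the south-east run for winter and the north-west run for midnight: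

winter: X share 68.6 %, length 310

midnight: X share 76.3 %, length 1040

The forecast also names midnight, but with 230 for winter and 760 for midnight, “giving about 29 µM chains begun, dead ones included”. My divisor is 22.1 µM, against its 29 µM.

The flasks give 360 for winter and 1020 for midnight, so midnight ends longer.

    G + Z → J + X (k = 3.30 M⁻¹ min⁻¹)
    G → L (k = 0.00117 min⁻¹)
    Z + Q → D (k = 66400 M⁻¹ min⁻¹)
    G + J → X + J, rate k4*[J]*[G] (k = 912 M⁻¹ min⁻¹)

The difference in G is the main reason: take that difference away, giving midnight winter's charge, and its 1020 becomes 360. Counting J per starting volume gives the share of the budget begun, which turns each ceiling into its length: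

winter: begun 86.2 %, length 360

midnight: begun 99.0 %, length 1020

A neighbouring flask, midnight's recipe with 0.012 mM of Z, has a ceiling of 5880. With its 37.2 % in X, that gives 2190, and the flask gives 2190 with 46 % of its G still unreacted.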